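**Plan**
1. Retrosynthetic cuts, in order: the O-helpers (two acetates put on, two phenol benzyl ethers taken off); C5–OH back to C5=O; C7–C1'' (benzylic CH2 to syringyl ring carbon); C5–C6 (cyclopropanol back to ester); C4–C5 (Claisen). This leaves zingerone (guaiacyl ring plus C1–C4).
2. Enabling feature: the C5 oxygen stands 1,3 to C7. The array C5(=O)–C6H2–C7H2–C1''(syringyl) is therefore the ring-opened (homoenolate) form of a 1-substituted cyclopropanol. C5, C6 and C7 are folded into a temporary three-membered ring whose strain drives the union with the syringyl bromide.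
3. The same event unveils the C5 ketone β to the C3 carbinol, which is the array a chelate-controlled 1,3-syn reduction needs. The ring helper is consumed in the key step itself.
4. Forward order of chain assembly: C1–C4 (zingerone) + C5 (dimethyl carbonate) → C3–OH → C6/C7 (EtMgBr) → syringyl ring → C5–OH → diacetate → free phenols. Both arenes are bought; none is built.
5. Stereochemistry: C3 (R) comes from Ru/(R)-BINAP hydrogenation of the β-keto ester. C5 (S, syn) is relayed from C3 through a boron chelate (Narasaka–Prasad).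

Key step: step 7

Remark: chain numbering follows the target (C1 next to the guaiacyl ring, C7 next to the syringyl ring, C1'' the syringyl carbon that bears the chain). The given SMILES is read as (3R,5S), the syn-diacetate. Zingerone and 4-bromo-2,6-dimethoxyphenol are taken as catalogue compounds.

**Step 1**
Reactants: 1 zingerone, 4-(4-hydroxy-3-methoxyphenyl)butan-2-one
Product: 2 4-[4-(benzyloxy)-3-methoxyphenyl]butan-2-one
Conditions: BnBr, K2CO3, acetone, reflux
Reagents that add atoms: benzyl bromide, BrCc1ccccc1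
Why: Williamson ether synthesis, in which the phenoxide formed by the weak base is benzylated by SN2 while the ketone is not enolised, so the acidic guaiacyl OH stays masked until the last step.

**Step 2**
Reactants: 2 4-[4-(benzyloxy)-3-methoxyphenyl]butan-2-one
Product: 3 methyl 5-[4-(benzyloxy)-3-methoxyphenyl]-3-oxopentanoate
Conditions: NaH, (MeO)2CO, THF, reflux; then aq. HCl
Reagents that add atoms: dimethyl carbonate, COC(=O)OC
Why: Crossed Claisen condensation (C-carbomethoxylation of a methyl ketone), in which acylation under equilibrating conditions should end at the less hindered methyl terminus (future C4) because that product is drained off as its stabilised β-keto ester enolate, bringing in the future C5.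

**Step 3**
Reactants: 3 methyl 5-[4-(benzyloxy)-3-methoxyphenyl]-3-oxopentanoate
Product: 4 methyl (3R)-5-[4-(benzyloxy)-3-methoxyphenyl]-3-hydroxypentanoate
Conditions: H2 (10 bar), RuCl2[(R)-BINAP] (0.5 mol %), MeOH, 50 °C
Reagents that add atoms: none
Why: Noyori asymmetric hydrogenation of a β-keto ester, in which the ester carbonyl chelates ruthenium and the (R)-BINAP ligand selects the ketone face that should give the R carbinol (the established sense for 3-oxo esters with an unbranched chain), while benzyl ether and arenes are inert to this catalyst.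

**Step 4**
Reactants: 4 methyl (3R)-5-[4-(benzyloxy)-3-methoxyphenyl]-3-hydroxypentanoate
Product: 5 methyl (3R)-5-[4-(benzyloxy)-3-methoxyphenyl]-3-[(tert-butyldimethylsilyl)oxy]pentanoate
Conditions: TBSCl, imidazole, DMF, rt
Reagents that add atoms: tert-butyldimethylsilyl chloride, CC(C)(C)[Si](C)(C)Cl
Why: Imidazole-promoted O-silylation of a secondary alcohol, which does not touch the stereocentre and gives an ether that withstands the Grignard reagent, the titanium alkoxide and the carbonate base of the next steps.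

**Step 5**
Reactants: 5 methyl (3R)-5-[4-(benzyloxy)-3-methoxyphenyl]-3-[(tert-butyldimethylsilyl)oxy]pentanoate
Product: 6 1-{(2R)-4-[4-(benzyloxy)-3-methoxyphenyl]-2-[(tert-butyldimethylsilyl)oxy]butyl}cyclopropan-1-ol
Conditions: EtMgBr (3 equiv), Ti(Oi-Pr)4 (0.3 equiv), THF, 0 °C to rt; then sat. aq. NH4Cl
Reagents that add atoms: ethylmagnesium bromide, CC[Mg]Br
Why: Kulinkovich cyclopropanation, in which the titanacyclopropane acts as a 1,2-dicarbanion toward the ester carbonyl so that C5 becomes the carbinol carbon and C6/C7 the two ring CH2 groups, with silyl ether, benzyl ether and C3 left untouched.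

**Step 6**
Reactants: 7 4-bromo-2,6-dimethoxyphenol
Product: 8 2-(benzyloxy)-5-bromo-1,3-dimethoxybenzene
Conditions: BnBr, K2CO3, DMF, 50 °C
Reagents that add atoms: benzyl bromide, BrCc1ccccc1
Why: Williamson ether synthesis on the flanked but still nucleophilic syringyl phenoxide, which removes the acidic OH before the base-mediated palladium coupling and uses the same protecting group as the guaiacyl ring for one joint release.

**Step 7**
Reactants: 6 1-{(2R)-4-[4-(benzyloxy)-3-methoxyphenyl]-2-[(tert-butyldimethylsilyl)oxy]butyl}cyclopropan-1-ol; 8 2-(benzyloxy)-5-bromo-1,3-dimethoxybenzene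
Product: 9 (5R)-7-[4-(benzyloxy)-3-methoxyphenyl]-1-[4-(benzyloxy)-3,5-dimethoxyphenyl]-5-[(tert-butyldimethylsilyl)oxy]heptan-3-one
Conditions: Pd(OAc)2 (5 mol %), XPhos (10 mol %), Cs2CO3 (2 equiv), toluene, 80 °C
Reagents that add atoms: none
Why: Oxidative addition of Pd(0) into the C1''–Br bond of 8, exchange of bromide for the cyclopropanolate of 6 and strain-driven β-carbon elimination of a C5–CH2 ring bond should give the palladium homoenolate Ar–Pd–C7H2–C6H2–C5(=O)R, whose reductive elimination forms the C7–C1'' bond and at the same time releases the C5 ketone. The closest known reaction type is the palladium-catalysed cross-coupling of 1-alkylcyclopropanols (ketone homoenolates) with aryl bromides. No ring is closed (the temporary three-membered ring is opened) and no stereocentre is created, and C3 lies outside the reacting atoms and keeps its R configuration. The step needs reductive elimination to outrun β-hydride elimination at C6 (which leads to the vinyl ketone) and protonation to the ethyl ketone, which the bulky electron-rich biaryl phosphine and the dry non-polar medium are chosen to secure. Site selectivity is built in, since the two ring CH2 groups are constitutionally equivalent so that either cleavage gives the same chain, and the bromine fixes the ring carbon para to the protected O4''. The silyl ether keeps the C3 oxygen from binding palladium and from retro-aldol or elimination pathways, and the benzyl ethers keep both phenols out of the base.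

**Step 8**
Reactants: 9 (5R)-7-[4-(benzyloxy)-3-methoxyphenyl]-1-[4-(benzyloxy)-3,5-dimethoxyphenyl]-5-[(tert-butyldimethylsilyl)oxy]heptan-3-one
Product: 10 (5R)-7-[4-(benzyloxy)-3-methoxyphenyl]-1-[4-(benzyloxy)-3,5-dimethoxyphenyl]-5-hydroxyheptan-3-one
Conditions: HF·pyridine, pyridine, THF, 0 °C to rt
Reagents that add atoms: none
Why: Fluoride-driven desilylation in a buffered, weakly acidic medium, chosen because it avoids the basic conditions under which a β-hydroxy ketone would eliminate or undergo retro-aldol cleavage, so C3 should stay intact.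

**Step 9**
Reactants: 10 (5R)-7-[4-(benzyloxy)-3-methoxyphenyl]-1-[4-(benzyloxy)-3,5-dimethoxyphenyl]-5-hydroxyheptan-3-one
Product: 12 (3R,5S)-1-[4-(benzyloxy)-3-methoxyphenyl]-7-[4-(benzyloxy)-3,5-dimethoxyphenyl]heptane-3,5-diol, via diethylboron chelate 11 (not isolated)
Conditions: Et2BOMe, THF/MeOH (4:1), −78 °C; NaBH4, −78 °C; then H2O2, pH 7 buffer, 0 °C
Reagents that add atoms: none
Why: Narasaka–Prasad reduction, in which boron ties the C3 oxygen and the C5 carbonyl into a six-membered half-chair with the C3 side chain pseudo-equatorial and external hydride adds axially, which should set C5 as S, syn to C3.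

**Step 10**
Reactants: 12 (3R,5S)-1-[4-(benzyloxy)-3-methoxyphenyl]-7-[4-(benzyloxy)-3,5-dimethoxyphenyl]heptane-3,5-diol
Product: 13 (3R,5S)-1-[4-(benzyloxy)-3-methoxyphenyl]-7-[4-(benzyloxy)-3,5-dimethoxyphenyl]heptane-3,5-diyl diacetate
Conditions: Ac2O, pyridine, DMAP (cat.), CH2Cl2, rt
Reagents that add atoms: acetic anhydride, CC(=O)OC(C)=O
Why: DMAP-catalysed acylation at oxygen with retention at both carbinol carbons, in which only the two secondary alcohols can react because both phenols are still benzylated.

**Step 11**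
Reactants: 13 (3R,5S)-1-[4-(benzyloxy)-3-methoxyphenyl]-7-[4-(benzyloxy)-3,5-dimethoxyphenyl]heptane-3,5-diyl diacetate
Product: 14 (3R,5S)-1-(4-hydroxy-3-methoxyphenyl)-7-(4-hydroxy-3,5-dimethoxyphenyl)heptane-3,5-diyl diacetate (target)
Conditions: H2 (1 atm), 10 % Pd/C, EtOAc, rt
Reagents that add atoms: none
Why: Catalytic hydrogenolysis of the two aryl benzyl ethers under neutral conditions, which should free both phenols in one operation without cleaving or shifting the non-benzylic secondary acetates.

**Compound list**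
1 | zingerone, 4-(4-hydroxy-3-methoxyphenyl)butan-2-one | COc1cc(CCC(C)=O)ccc1O | starting material
2 | 4-[4-(benzyloxy)-3-methoxyphenyl]butan-2-one | COc1cc(CCC(C)=O)ccc1OCc1ccccc1 | intermediate
3 | methyl 5-[4-(benzyloxy)-3-methoxyphenyl]-3-oxopentanoate | COc1cc(CCC(=O)CC(=O)OC)ccc1OCc1ccccc1 | intermediate
4 | methyl (3R)-5-[4-(benzyloxy)-3-methoxyphenyl]-3-hydroxypentanoate | COc1cc(CC[C@H](CC(=O)OC)O)ccc1OCc1ccccc1 | intermediate
5 | methyl (3R)-5-[4-(benzyloxy)-3-methoxyphenyl]-3-[(tert-butyldimethylsilyl)oxy]pentanoate | COc1cc(CC[C@H](CC(=O)OC)O[Si](C)(C)C(C)(C)C)ccc1OCc1ccccc1 | intermediate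
6 | 1-{(2R)-4-[4-(benzyloxy)-3-methoxyphenyl]-2-[(tert-butyldimethylsilyl)oxy]butyl}cyclopropan-1-ol | COc1cc(CC[C@H](CC2(O)CC2)O[Si](C)(C)C(C)(C)C)ccc1OCc1ccccc1 | intermediate
7 | 4-bromo-2,6-dimethoxyphenol | COc1cc(Br)cc(OC)c1O | starting material
8 | 2-(benzyloxy)-5-bromo-1,3-dimethoxybenzene | COc1cc(Br)cc(OC)c1OCc1ccccc1 | intermediate
9 | (5R)-7-[4-(benzyloxy)-3-methoxyphenyl]-1-[4-(benzyloxy)-3,5-dimethoxyphenyl]-5-[(tert-butyldimethylsilyl)oxy]heptan-3-one | COc1cc(CC[C@H](CC(=O)CCc2cc(OC)c(OCc3ccccc3)c(OC)c2)O[Si](C)(C)C(C)(C)C)ccc1OCc1ccccc1 | intermediate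
10 | (5R)-7-[4-(benzyloxy)-3-methoxyphenyl]-1-[4-(benzyloxy)-3,5-dimethoxyphenyl]-5-hydroxyheptan-3-one | COc1cc(CC[C@H](CC(=O)CCc2cc(OC)c(OCc3ccccc3)c(OC)c2)O)ccc1OCc1ccccc1 | intermediate
11 | diethylboron chelate (O-diethylboryl derivative of 10, boron coordinated to the ketone oxygen) | COc1cc(CC[C@H](CC(=O)CCc2cc(OC)c(OCc3ccccc3)c(OC)c2)OB(CC)CC)ccc1OCc1ccccc1 | intermediate
12 | (3R,5S)-1-[4-(benzyloxy)-3-methoxyphenyl]-7-[4-(benzyloxy)-3,5-dimethoxyphenyl]heptane-3,5-diol | COc1cc(CC[C@H](C[C@H](CCc2cc(OC)c(OCc3ccccc3)c(OC)c2)O)O)ccc1OCc1ccccc1 | intermediate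
13 | (3R,5S)-1-[4-(benzyloxy)-3-methoxyphenyl]-7-[4-(benzyloxy)-3,5-dimethoxyphenyl]heptane-3,5-diyl diacetate | COc1cc(CC[C@H](C[C@H](CCc2cc(OC)c(OCc3ccccc3)c(OC)c2)OC(C)=O)OC(C)=O)ccc1OCc1ccccc1 | intermediate
14 | (3R,5S)-1-(4-hydroxy-3-methoxyphenyl)-7-(4-hydroxy-3,5-dimethoxyphenyl)heptane-3,5-diyl diacetate | COc1cc(CC[C@H](C[C@H](CCc2cc(OC)c(O)c(OC)c2)OC(C)=O)OC(C)=O)ccc1O | target

Total step count: 11. Longest linear sequence: 10 (steps 1–5 and 7–11).

**Steps most likely to fail**

Step 7. With the electron-rich aryl bromide, β-hydride elimination or protonation of the palladium homoenolate may outrun reductive elimination. The carbonate base may also induce β-elimination of the silyloxy group in the product. The fallback makes the same bond by Heck arylation with isomerisation of an allylic alcohol; it sets out from 5 and comes back at 9.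
- DIBAL-H (CH2Cl2, −78 °C) should give (3R)-5-[4-(benzyloxy)-3-methoxyphenyl]-3-[(tert-butyldimethylsilyl)oxy]pentanal F1.
- Vinylmagnesium bromide (THF, −78 °C) should give (5R)-7-[4-(benzyloxy)-3-methoxyphenyl]-5-[(tert-butyldimethylsilyl)oxy]hept-1-en-3-ol F2. Both epimers at the new carbinol serve, because that carbon becomes the ketone.
- Heck reaction of F2 with 8 (Pd(OAc)2, Bu4NCl, NaHCO3, DMF, 80 °C) places the aryl group on the terminal carbon. β-Hydride elimination toward the carbinol C–H then gives the enol, and with it ketone 9.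

Step 5. The titanium-mediated cyclopropanation may stall, or give way to simple Grignard addition or reduction at the ester, if the β-oxygen ties up titanium. The fallback builds the ring by cyclopropanation of an enol ether; it sets out from 5 and comes back at 6.
- MeNH(OMe)·HCl with i-PrMgCl (THF, −10 °C) should give the Weinreb amide (3R)-5-[4-(benzyloxy)-3-methoxyphenyl]-3-[(tert-butyldimethylsilyl)oxy]-N-methoxy-N-methylpentanamide F3.
- MeMgBr should give (4R)-6-[4-(benzyloxy)-3-methoxyphenyl]-4-[(tert-butyldimethylsilyl)oxy]hexan-2-one F4.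
- Kinetic enolisation (LDA, TMSCl, THF, −78 °C) should give the terminal enol ether {[(4R)-6-[4-(benzyloxy)-3-methoxyphenyl]-4-[(tert-butyldimethylsilyl)oxy]hex-1-en-2-yl]oxy}trimethylsilane F5.
- Simmons–Smith cyclopropanation (Et2Zn, CH2I2, CH2Cl2, 0 °C) should give the O-trimethylsilyl ether of 6 F6.
- K2CO3 in MeOH at 0 °C should remove only the trimethylsilyl group, which gives 6.

Step 9. Incomplete chelate formation would lead to poor facial selectivity in the hydride delivery. The fallback replaces substrate control by catalyst control and adds a separable derivative; it sets out from 10 and comes back at 12.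
- Hydroxyl-directed hydrogenation of 10 with RuCl2[(S)-BINAP] (H2, MeOH) should favour the S carbinol at C5.
- The crude diol is converted (2,2-dimethoxypropane, PPTS) into the syn-acetonide (4R,6S)-4-{2-[4-(benzyloxy)-3-methoxyphenyl]ethyl}-6-{2-[4-(benzyloxy)-3,5-dimethoxyphenyl]ethyl}-2,2-dimethyl-1,3-dioxane F7.
- F7 is freed from any anti isomer by chromatography and then cleaved (80 % aq. AcOH, 40 °C) to 12.

**Further compounds**
F1 | step 7 | (3R)-5-[4-(benzyloxy)-3-methoxyphenyl]-3-[(tert-butyldimethylsilyl)oxy]pentanal | COc1cc(CC[C@H](CC=O)O[Si](C)(C)C(C)(C)C)ccc1OCc1ccccc1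
F2 | step 7 | (5R)-7-[4-(benzyloxy)-3-methoxyphenyl]-5-[(tert-butyldimethylsilyl)oxy]hept-1-en-3-ol (both C3 epimers) | COc1cc(CC[C@H](CC(O)C=C)O[Si](C)(C)C(C)(C)C)ccc1OCc1ccccc1
F3 | step 5 | (3R)-5-[4-(benzyloxy)-3-methoxyphenyl]-3-[(tert-butyldimethylsilyl)oxy]-N-methoxy-N-methylpentanamide | COc1cc(CC[C@H](CC(=O)N(C)OC)O[Si](C)(C)C(C)(C)C)ccc1OCc1ccccc1
F4 | step 5 | (4R)-6-[4-(benzyloxy)-3-methoxyphenyl]-4-[(tert-butyldimethylsilyl)oxy]hexan-2-one | COc1cc(CC[C@H](CC(C)=O)O[Si](C)(C)C(C)(C)C)ccc1OCc1ccccc1
F5 | step 5 | {[(4R)-6-[4-(benzyloxy)-3-methoxyphenyl]-4-[(tert-butyldimethylsilyl)oxy]hex-1-en-2-yl]oxy}trimethylsilane | COc1cc(CC[C@H](CC(=C)O[Si](C)(C)C)O[Si](C)(C)C(C)(C)C)ccc1OCc1ccccc1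
F6 | step 5 | O-trimethylsilyl ether of 6 | COc1cc(CC[C@H](CC2(CC2)O[Si](C)(C)C)O[Si](C)(C)C(C)(C)C)ccc1OCc1ccccc1
F7 | step 9 | (4R,6S)-4-{2-[4-(benzyloxy)-3-methoxyphenyl]ethyl}-6-{2-[4-(benzyloxy)-3,5-dimethoxyphenyl]ethyl}-2,2-dimethyl-1,3-dioxane | COc1cc(CC[C@@H]2C[C@H](CCc3cc(OC)c(OCc4ccccc4)c(OC)c3)OC(C)(C)O2)ccc1OCc1ccccc1
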